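The pyrrolidine is disconnected at C3–N4 and C1–C9a; the latter bond also closes cyclopentene ring A (C9a, C10, C11, C12, C1; N4 is the ring nitrogen, C9 the ketone, C9a the quaternary carbon). Both form in one operation when a 2-substituted azepan-3-one condenses with a lactone aldehyde (C3) to a ketone-stabilised azomethine ylide (C9a–N4–C3) that adds across the terminal double bond (C1=C2) of a tethered 1,1-disubstituted allene, which also forms C2–C3. Two features are exploited: the N4–C9a–C9=O unit, which makes C9a the ylide carbon, and the tetrasubstituted C12=C1 alkene, endocyclic in ring A and exocyclic to the pyrrolidine, the untouched half of the allene.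

Key step: step 16

Remark on the chemistry: further locants used below are C13 (CHMe) of the ring-fused lactone and C18 (CHO) and C20 (CHMe) of the side-chain lactone. The aminoketone centre C9a of 22–24 is configurationally labile and becomes the planar ylide carbon, so 24 is drawn without a descriptor there.

Step 1
Reactants: 1 methyl (S)-3-hydroxy-2-methylpropanoate
Product: 2 methyl (S)-3-[(tert-butyldiphenylsilyl)oxy]-2-methylpropanoate
Conditions: TBDPSCl, imidazole, DMF, 0 °C to rt
Reagents that add atoms: tert-butyl(chloro)diphenylsilane, CC(C)(C)[Si](Cl)(c1ccccc1)c1ccccc1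
Why: Silylation of the primary alcohol with an acid-stable silyl group should be clean and does not touch the stereocentre.

Step 2
Reactants: 2 methyl (S)-3-[(tert-butyldiphenylsilyl)oxy]-2-methylpropanoate
Product: 4 (R)-tert-butyl[(2-methylbut-3-yn-1-yl)oxy]diphenylsilane, via aldehyde 3 (not isolated)
Conditions: iBu2AlH (1.05 equiv), CH2Cl2, −78 °C; then MeOH, K2CO3, dimethyl (1-diazo-2-oxopropyl)phosphonate, −78 °C to rt
Reagents that add atoms: dimethyl (1-diazo-2-oxopropyl)phosphonate, COP(=O)(OC)C(=[N+]=[N-])C(C)=O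
Why: Half-reduction of the ester and Seyferth–Gilbert homologation with the Ohira–Bestmann reagent in one pot should give the alkyne without isolating the epimerisable aldehyde; the descriptor changes from S to R only because the priorities change.

Step 3
Reactants: 4 (R)-tert-butyl[(2-methylbut-3-yn-1-yl)oxy]diphenylsilane
Product: 5 (R)-5-[(tert-butyldiphenylsilyl)oxy]-4-methylpent-2-yn-1-ol
Conditions: nBuLi, THF, −78 °C; (CH2O)n, −78 °C to rt
Reagents that add atoms: formaldehyde (as paraformaldehyde), C=O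
Why: Addition of the lithium acetylide to formaldehyde should give the primary propargylic alcohol.

Step 4
Reactants: 5 (R)-5-[(tert-butyldiphenylsilyl)oxy]-4-methylpent-2-yn-1-ol
Product: 6 (R)-[(5-bromo-2-methylpent-3-yn-1-yl)oxy](tert-butyl)diphenylsilane
Conditions: CBr4, PPh3, CH2Cl2, 0 °C
Reagents that add atoms: tetrabromomethane, BrC(Br)(Br)Br
Why: Appel bromination of a primary propargylic alcohol proceeds under neutral conditions that leave the silyl ether and the stereocentre intact.

Step 5
Reactants: 7 (S)-5-(hydroxymethyl)dihydrofuran-2(3H)-one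
Product: 8 (S)-5-{[(tert-butyldiphenylsilyl)oxy]methyl}dihydrofuran-2(3H)-one
Conditions: TBDPSCl, imidazole, DMF, 0 °C to rt
Reagents that add atoms: tert-butyl(chloro)diphenylsilane, CC(C)(C)[Si](Cl)(c1ccccc1)c1ccccc1
Why: Silylation of the primary alcohol gives a bulky C5 substituent that will steer the lactone enolate chemistry.

Step 6
Reactants: 8 (S)-5-{[(tert-butyldiphenylsilyl)oxy]methyl}dihydrofuran-2(3H)-one
Product: 9 (3R,5S)-5-{[(tert-butyldiphenylsilyl)oxy]methyl}-3-methyldihydrofuran-2(3H)-one
Conditions: LiN(iPr)2, THF, −78 °C; MeI, −78 °C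
Reagents that add atoms: iodomethane, CI
Why: Alkylation of the lactone enolate should occur on the face opposite to the C5 substituent and give the trans lactone.

Step 7
Reactants: 9 (3R,5S)-5-{[(tert-butyldiphenylsilyl)oxy]methyl}-3-methyldihydrofuran-2(3H)-one
Product: 10 (3S,5S)-5-{[(tert-butyldiphenylsilyl)oxy]methyl}-3-methyldihydrofuran-2(3H)-one
Conditions: LiN(iPr)2, THF, −78 °C; then saturated aqueous Na2SO4, −78 °C
Reagents that add atoms: none
Why: Kinetic protonation of the enolate from the face opposite to the C5 substituent should place the methyl group cis (3S); the minor trans epimer is separated and recycled.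

Step 8
Reactants: 10 (3S,5S)-5-{[(tert-butyldiphenylsilyl)oxy]methyl}-3-methyldihydrofuran-2(3H)-one
Product: 11 (3S,5S)-5-(hydroxymethyl)-3-methyldihydrofuran-2(3H)-one
Conditions: Bu4NF, AcOH, THF, 0 °C to rt
Reagents that add atoms: none
Why: Buffered fluoride desilylation should free the alcohol without epimerising the α-methyl centre.

Step 9
Reactants: 11 (3S,5S)-5-(hydroxymethyl)-3-methyldihydrofuran-2(3H)-one
Product: 12 (2S,4S)-4-methyl-5-oxotetrahydrofuran-2-carbaldehyde
Conditions: Dess–Martin periodinane, CH2Cl2, 0 °C to rt; used without chromatography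
Reagents that add atoms: none
Why: A non-basic oxidation should give the α-alkoxy aldehyde without loss of the adjacent stereocentre.

Step 10
Reactants: 13 ethyl glyoxylate, 14 4-methoxyaniline, 15 butanal
Product: 17 ethyl (2R,3R)-3-formyl-2-[(4-methoxyphenyl)amino]pentanoate, via imine 16 (not isolated)
Conditions: 13, 14, MgSO4, CH2Cl2, rt; filtration and evaporation; then 15 (2 equiv), D-proline (20 mol %), 1,4-dioxane, rt
Reagents that add atoms: none
Why: Proline-catalysed Mannich reaction: the (E)-enamine of butanal and D-proline adds to the (E)-imine through the acid-organised chair transition state to give the syn (2R,3R) adduct, the mirror image of the L-proline outcome, which sets the future C10.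

Step 11
Reactants: 17 ethyl (2R,3R)-3-formyl-2-[(4-methoxyphenyl)amino]pentanoate, 6 (R)-[(5-bromo-2-methylpent-3-yn-1-yl)oxy](tert-butyl)diphenylsilane
Product: 19 (3R,4R,5S)-5-{(4R)-5-[(tert-butyldiphenylsilyl)oxy]-4-methylpenta-1,2-dien-3-yl}-4-ethyl-3-[(4-methoxyphenyl)amino]dihydrofuran-2(3H)-one, via hydroxy ester 18 (not isolated)
Conditions: In powder, THF/H2O (2:1), rt; then PPTS (cat.), toluene, 50 °C
Reagents that add atoms: none
Why: Barbier-type propargylation: the organoindium from the γ-substituted propargyl bromide adds through its substituted terminus (SE2′) to give the allenyl carbinol, Felkin–Anh attack anti to the CH(NHAr)CO2Et group sets the future C11 as S (syn to ethyl), and acid closes the γ-lactone, at which stage minor isomers are removed.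

Step 12
Reactants: 19 (3R,4R,5S)-5-{(4R)-5-[(tert-butyldiphenylsilyl)oxy]-4-methylpenta-1,2-dien-3-yl}-4-ethyl-3-[(4-methoxyphenyl)amino]dihydrofuran-2(3H)-one
Product: 20 (2R,3R,4S)-5-{(2R)-1-[(tert-butyldiphenylsilyl)oxy]propan-2-yl}-3-ethyl-4-hydroxy-N-methoxy-2-[(4-methoxyphenyl)amino]-N-methylhepta-5,6-dienamide
Conditions: MeNH(OMe)·HCl, AlMe3, CH2Cl2, 0 °C to rt
Reagents that add atoms: N,O-dimethylhydroxylamine hydrochloride, CNOC.Cl
Why: Aluminium amide aminolysis of the lactone (Weinreb amide formation) should open the ring and release the C11 hydroxyl.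

Step 13
Reactants: 20 (2R,3R,4S)-5-{(2R)-1-[(tert-butyldiphenylsilyl)oxy]propan-2-yl}-3-ethyl-4-hydroxy-N-methoxy-2-[(4-methoxyphenyl)amino]-N-methylhepta-5,6-dienamide
Product: 21 (2R,3R,4S)-4-[(tert-butyldimethylsilyl)oxy]-5-{(2R)-1-[(tert-butyldiphenylsilyl)oxy]propan-2-yl}-3-ethyl-N-methoxy-2-[(4-methoxyphenyl)amino]-N-methylhepta-5,6-dienamide
Conditions: tBuMe2SiOTf, 2,6-lutidine, CH2Cl2, −78 to 0 °C
Reagents that add atoms: tert-butyldimethylsilyl trifluoromethanesulfonate, CC(C)(C)[Si](C)(C)OS(=O)(=O)C(F)(F)F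
Why: Silylation of the hindered secondary alcohol prevents relactonisation and hemiketal formation in the following steps.

Step 14
Reactants: 21 (2R,3R,4S)-4-[(tert-butyldimethylsilyl)oxy]-5-{(2R)-1-[(tert-butyldiphenylsilyl)oxy]propan-2-yl}-3-ethyl-N-methoxy-2-[(4-methoxyphenyl)amino]-N-methylhepta-5,6-dienamide
Product: 22 (6R,7R,8S)-8-[(tert-butyldimethylsilyl)oxy]-9-{(2R)-1-[(tert-butyldiphenylsilyl)oxy]propan-2-yl}-1-chloro-7-ethyl-6-[(4-methoxyphenyl)amino]undeca-9,10-dien-5-one
Conditions: Cl(CH2)4MgBr (3 equiv, from 1-bromo-4-chlorobutane and Mg), THF, 0 °C to rt; aqueous NH4Cl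
Reagents that add atoms: 4-chlorobutylmagnesium bromide, ClCCCC[Mg]Br
Why: Weinreb ketone synthesis: the chelated tetrahedral intermediate prevents over-addition and the first equivalent of reagent is spent on the N–H.

Step 15
Reactants: 22 (6R,7R,8S)-8-[(tert-butyldimethylsilyl)oxy]-9-{(2R)-1-[(tert-butyldiphenylsilyl)oxy]propan-2-yl}-1-chloro-7-ethyl-6-[(4-methoxyphenyl)amino]undeca-9,10-dien-5-one
Product: 24 2-{(3R,4S)-4-[(tert-butyldimethylsilyl)oxy]-5-[(2R)-1-[(tert-butyldiphenylsilyl)oxy]propan-2-yl]hepta-5,6-dien-3-yl}azepan-3-one (either configuration at C2), via aminoketone 23 (not isolated)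
Conditions: (NH4)2Ce(NO3)6 (3 equiv), MeCN/H2O (4:1), 0 °C; NaHCO3 work-up; then K2CO3, NaI (20 mol %), MeCN (high dilution), 60 °C
Reagents that add atoms: none
Why: Oxidative N-dearylation of the 4-methoxyphenyl amine frees the primary amine, which should close the seven-membered ring by intramolecular N-alkylation (7-exo-tet, Finkelstein-assisted).

Step 16
Reactants: 24 2-{(3R,4S)-4-[(tert-butyldimethylsilyl)oxy]-5-[(2R)-1-[(tert-butyldiphenylsilyl)oxy]propan-2-yl]hepta-5,6-dien-3-yl}azepan-3-one, 12 (2S,4S)-4-methyl-5-oxotetrahydrofuran-2-carbaldehyde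
Product: 26 (3S,9aR,10R,11S)-tricyclic aminoketone bearing C11–OSitBuMe2 plus the (13R)-CH(CH3)CH2OSitBuPh2 group at C12 plus the (18S,20S)-lactone at C3, via azomethine ylide 25 (not isolated)
Conditions: 12 (1.5 equiv, freshly prepared), toluene, 4 Å molecular sieves, 60 °C then 110 °C
Reagents that add atoms: none
Why: The secondary amine of 24 condenses with 12 to an iminium ion, loss of the C9a proton (flanked by N4+ and the C9 ketone) gives the ketone-stabilised azomethine ylide 25, and this adds suprafacially across the terminal C1=C2 π-bond of the allene, so that C3–N4 (condensation) and C1–C9a plus C2–C3 (cycloaddition) form in one operation and the proximal allene π-bond survives as the C12=C1 alkene. The closest known reaction type is the intramolecular (3+2) cycloaddition of azomethine ylides, generated by condensing secondary α-amino carbonyl compounds with aldehydes, onto tethered unactivated alkenes; 1,3-dipoles are also known to add to the C=C bonds of allenes. Ring A closes in the fused mode through the three-atom tether C10–C11–C12 from the ylide carbon to the central allene carbon, whose reacting π-lobe lies in the plane of the C12 substituents and hence in the plane of the forming cyclopentene, and the pyrrolidine closes as the (3+2) ring itself. C9a is controlled by the C10 stereocentre through allylic 1,3-strain: the tether holds C11 below the ylide plane on the C9 side, so the position eclipsing the N4=C3 side is taken by C10–H and not by ethyl, which should put ethyl anti to N4 and syn to C9 (9aR); C3 is controlled by the ylide geometry, the lactone residue lying anti to the fully substituted C9a, which should place it cis to C9 on the new pyrrolidine (3S). The step needs reaction at the distal and not the proximal allene π-bond, fused and not bridged regiochemistry, and retention of C18; the first two are secured by the short tether (the alternatives would give a four-membered ring or a bridgehead alkene) and the last by the much higher acidity of C9a–H compared with C18–H in the iminium ion.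

Step 17
Reactants: 26 (3S,9aR,10R,11S)-tricyclic aminoketone bis-silyl ether
Product: 27 (3S,9aR,10R,11S,13R,18S,20S)-diol with C11–OH and C12–CH(CH3)CH2OH
Conditions: Bu4NF (4 equiv), AcOH (4 equiv), THF, rt to 45 °C
Reagents that add atoms: none
Why: Buffered fluoride should remove both silyl groups without epimerising the α-methyl lactone or touching the aminoketone.

Step 18
Reactants: 27 (3S,9aR,10R,11S,13R,18S,20S)-diol
Product: 30 target CNP0315436.2, via hydroxy aldehyde 28 (not isolated), via lactol 29 (not isolated)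
Conditions: TEMPO (20 mol %), PhI(OAc)2 (2.5 equiv), CH2Cl2, rt
Reagents that add atoms: none
Why: Oxoammonium oxidation should take the primary alcohol to the aldehyde, which is trapped by the C11 hydroxyl as the lactol and oxidised on to the γ-lactone; the conditions are neutral, so C13 (β,γ-unsaturated, from compound 1) is not deprotonated.

Compound list
1 | methyl (S)-3-hydroxy-2-methylpropanoate | COC(=O)[C@@H](C)CO | starting material
2 | methyl (S)-3-[(tert-butyldiphenylsilyl)oxy]-2-methylpropanoate | COC(=O)[C@@H](C)CO[Si](c1ccccc1)(c1ccccc1)C(C)(C)C | intermediate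
3 | (S)-3-[(tert-butyldiphenylsilyl)oxy]-2-methylpropanal | O=C[C@@H](C)CO[Si](c1ccccc1)(c1ccccc1)C(C)(C)C | intermediate
4 | (R)-tert-butyl[(2-methylbut-3-yn-1-yl)oxy]diphenylsilane | C#C[C@@H](C)CO[Si](c1ccccc1)(c1ccccc1)C(C)(C)C | intermediate
5 | (R)-5-[(tert-butyldiphenylsilyl)oxy]-4-methylpent-2-yn-1-ol | OCC#C[C@@H](C)CO[Si](c1ccccc1)(c1ccccc1)C(C)(C)C | intermediate
6 | (R)-[(5-bromo-2-methylpent-3-yn-1-yl)oxy](tert-butyl)diphenylsilane | BrCC#C[C@@H](C)CO[Si](c1ccccc1)(c1ccccc1)C(C)(C)C | intermediate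
7 | (S)-5-(hydroxymethyl)dihydrofuran-2(3H)-one | OC[C@@H]1CCC(=O)O1 | starting material
8 | (S)-5-{[(tert-butyldiphenylsilyl)oxy]methyl}dihydrofuran-2(3H)-one | CC(C)(C)[Si](OC[C@@H]1CCC(=O)O1)(c1ccccc1)c1ccccc1 | intermediate
9 | (3R,5S)-5-{[(tert-butyldiphenylsilyl)oxy]methyl}-3-methyldihydrofuran-2(3H)-one (trans) | CC(C)(C)[Si](OC[C@@H]1C[C@@H](C)C(=O)O1)(c1ccccc1)c1ccccc1 | intermediate
10 | (3S,5S)-5-{[(tert-butyldiphenylsilyl)oxy]methyl}-3-methyldihydrofuran-2(3H)-one (cis) | CC(C)(C)[Si](OC[C@@H]1C[C@H](C)C(=O)O1)(c1ccccc1)c1ccccc1 | intermediate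
11 | (3S,5S)-5-(hydroxymethyl)-3-methyldihydrofuran-2(3H)-one | OC[C@@H]1C[C@H](C)C(=O)O1 | intermediate
12 | (2S,4S)-4-methyl-5-oxotetrahydrofuran-2-carbaldehyde | O=C[C@@H]1C[C@H](C)C(=O)O1 | intermediate
13 | ethyl glyoxylate | CCOC(=O)C=O | starting material
14 | 4-methoxyaniline | COc1ccc(N)cc1 | starting material
15 | butanal | CCCC=O | starting material
16 | ethyl (E)-2-[(4-methoxyphenyl)imino]acetate | CCOC(=O)/C=N/c1ccc(OC)cc1 | intermediate
17 | ethyl (2R,3R)-3-formyl-2-[(4-methoxyphenyl)amino]pentanoate | CC[C@H]([C@@H](Nc1ccc(OC)cc1)C(=O)OCC)C=O | intermediate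
18 | ethyl (2R,3R,4S)-5-{(2R)-1-[(tert-butyldiphenylsilyl)oxy]propan-2-yl}-3-ethyl-4-hydroxy-2-[(4-methoxyphenyl)amino]hepta-5,6-dienoate | CC[C@H]([C@@H](Nc1ccc(OC)cc1)C(=O)OCC)[C@H](O)C(=C=C)[C@@H](C)CO[Si](c1ccccc1)(c1ccccc1)C(C)(C)C | intermediate
19 | (3R,4R,5S)-5-{(4R)-5-[(tert-butyldiphenylsilyl)oxy]-4-methylpenta-1,2-dien-3-yl}-4-ethyl-3-[(4-methoxyphenyl)amino]dihydrofuran-2(3H)-one | CC[C@@H]1[C@@H](Nc2ccc(OC)cc2)C(=O)O[C@@H]1C(=C=C)[C@@H](C)CO[Si](c2ccccc2)(c2ccccc2)C(C)(C)C | intermediate
20 | (2R,3R,4S)-hydroxy Weinreb amide (N-methoxy-N-methyl amide of the acid of 18) | CC[C@H]([C@@H](Nc1ccc(OC)cc1)C(=O)N(C)OC)[C@H](O)C(=C=C)[C@@H](C)CO[Si](c1ccccc1)(c1ccccc1)C(C)(C)C | intermediate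
21 | (2R,3R,4S)-4-O-tert-butyldimethylsilyl ether of 20 | CC[C@H]([C@@H](Nc1ccc(OC)cc1)C(=O)N(C)OC)[C@H](O[Si](C)(C)C(C)(C)C)C(=C=C)[C@@H](C)CO[Si](c1ccccc1)(c1ccccc1)C(C)(C)C | intermediate
22 | (6R,7R,8S)-8-[(tert-butyldimethylsilyl)oxy]-9-{(2R)-1-[(tert-butyldiphenylsilyl)oxy]propan-2-yl}-1-chloro-7-ethyl-6-[(4-methoxyphenyl)amino]undeca-9,10-dien-5-one | CC[C@H]([C@@H](Nc1ccc(OC)cc1)C(=O)CCCCCl)[C@H](O[Si](C)(C)C(C)(C)C)C(=C=C)[C@@H](C)CO[Si](c1ccccc1)(c1ccccc1)C(C)(C)C | intermediate
23 | (6R,7R,8S)-6-amino analogue of 22 (primary aminoketone) | CC[C@H]([C@@H](N)C(=O)CCCCCl)[C@H](O[Si](C)(C)C(C)(C)C)C(=C=C)[C@@H](C)CO[Si](c1ccccc1)(c1ccccc1)C(C)(C)C | intermediate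
24 | 2-{(3R,4S)-4-[(tert-butyldimethylsilyl)oxy]-5-[(2R)-1-[(tert-butyldiphenylsilyl)oxy]propan-2-yl]hepta-5,6-dien-3-yl}azepan-3-one (C2 undefined) | CC[C@H](C1NCCCCC1=O)[C@H](O[Si](C)(C)C(C)(C)C)C(=C=C)[C@@H](C)CO[Si](c1ccccc1)(c1ccccc1)C(C)(C)C | intermediate
25 | azomethine ylide (iminium enolate) from 24 and 12 | CC[C@H](C1=C([O-])CCCC[N+]1=C[C@@H]1C[C@H](C)C(=O)O1)[C@H](O[Si](C)(C)C(C)(C)C)C(=C=C)[C@@H](C)CO[Si](c1ccccc1)(c1ccccc1)C(C)(C)C | intermediate
26 | (3S,9aR,10R,11S,13R,18S,20S)-cycloadduct: azepan-3-one (N4, C5–C9, C9a), pyrrolidine (N4, C9a, C1, C2, C3) and cyclopentene (C9a, C10, C11, C12=C1) with ethyl at C10, OSitBuMe2 at C11, CH(CH3)CH2OSitBuPh2 at C12 and the 4-methyl-5-oxotetrahydrofuran-2-yl group at C3 | CC[C@H]1[C@H](O[Si](C)(C)C(C)(C)C)C([C@@H](C)CO[Si](c2ccccc2)(c2ccccc2)C(C)(C)C)=C2C[C@@H]([C@@H]3C[C@H](C)C(=O)O3)N3CCCCC(=O)[C@]213 | intermediate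
27 | (3S,9aR,10R,11S,13R,18S,20S)-diol (C11–OH, C12–CH(CH3)CH2OH) | CC[C@H]1[C@H](O)C([C@@H](C)CO)=C2C[C@@H]([C@@H]3C[C@H](C)C(=O)O3)N3CCCCC(=O)[C@]213 | intermediate
28 | hydroxy aldehyde (C11–OH, C12–CH(CH3)CHO) | CC[C@H]1[C@H](O)C([C@@H](C)C=O)=C2C[C@@H]([C@@H]3C[C@H](C)C(=O)O3)N3CCCCC(=O)[C@]213 | intermediate
29 | lactol (mixture at the hemiacetal carbon) | CC[C@H]1[C@@H]2OC(O)[C@H](C)C2=C2C[C@@H]([C@@H]3C[C@H](C)C(=O)O3)N3CCCCC(=O)[C@]213 | intermediate
30 | CNP0315436.2, (3S,9aR,10R,11S,13R,18S,20S) | CC[C@H]1[C@@H]2OC(=O)[C@H](C)C2=C2C[C@@H]([C@@H]3C[C@H](C)C(=O)O3)N3CCCCC(=O)[C@]213 | target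

Total step count: 18. Longest linear sequence: 12 steps (steps 1–4, then 11–18, from compound 1).

Steps most likely to fail

1. Step 16. The unactivated allene may add too slowly to the stabilised ylide, or the hindered secondary amine may condense sluggishly, so that iminium–enamine equilibration toward C18 erodes the lactone stereocentre before cycloaddition. The fallback sets out from 22 and comes back at 26, changing both the dipole and the order of ring construction. Compound 22 is dearylated as in step 15, but the ammonium salt of 23 is condensed at once with 12 (Et3N, MgSO4, CH2Cl2) to the aldimine F1. Heating F1 in toluene (or AgOAc/Et3N) generates the N–H or N-metalated azomethine ylide from the imine, which cannot form an enamine toward C18, and cycloaddition gives the N–H pyrrolidine F2. K2CO3 and NaI in MeCN then close the azepanone ring by intramolecular N-alkylation to give 26.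

2. Step 11. Transfer of the propargyl instead of the allenyl unit and weak Felkin–Anh control at the new carbinol would give regio- and stereoisomeric mixtures. The fallback sets out from 4 and 17 and comes back at 19. Alkyne 4 is lithiated (nBuLi) and alkylated with (iodomethyl)trimethylsilane to the propargylsilane F3. Its BF3·OEt2-promoted addition to 17 (CH2Cl2, −78 °C) can only proceed by SE2′ through an open transition state, which should give the allenyl carbinol 18 alone and with stronger Felkin–Anh bias; lactonisation as before gives 19.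

3. Step 15. Self-condensation of the free primary aminoketone (dihydropyrazine formation) may compete with seven-membered ring closure, and the oxidant may attack the liberated amine. The fallback sets out from 22 and comes back at 24 by reversing the order. The aryl amine of 22 is cyclised first (NaI, K2CO3, DMF, 80 °C) to the N-aryl azepanone F4, in which no primary amine is ever free, and the 4-methoxyphenyl group is then removed oxidatively ((NH4)2Ce(NO3)6, MeCN/H2O, 0 °C) to give 24.

Further compounds
F1 | step 16 | (E)-aldimine from aminoketone 23 and aldehyde 12 | CC[C@H]([C@@H](/N=C/[C@@H]1C[C@H](C)C(=O)O1)C(=O)CCCCCl)[C@H](O[Si](C)(C)C(C)(C)C)C(=C=C)[C@@H](C)CO[Si](c1ccccc1)(c1ccccc1)C(C)(C)C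
F2 | step 16 | N–H pyrrolidine cycloadduct with a 5-chloropentanoyl group at C9a | CC[C@H]1[C@H](O[Si](C)(C)C(C)(C)C)C([C@@H](C)CO[Si](c2ccccc2)(c2ccccc2)C(C)(C)C)=C2C[C@@H]([C@@H]3C[C@H](C)C(=O)O3)N[C@@]21C(=O)CCCCCl
F3 | step 11 | (R)-tert-butyl{[2-methyl-5-(trimethylsilyl)pent-3-yn-1-yl]oxy}diphenylsilane | C[Si](C)(C)CC#C[C@@H](C)CO[Si](c1ccccc1)(c1ccccc1)C(C)(C)C
F4 | step 15 | N-(4-methoxyphenyl) derivative of azepanone 24 | CC[C@H](C1N(c2ccc(OC)cc2)CCCCC1=O)[C@H](O[Si](C)(C)C(C)(C)C)C(=C=C)[C@@H](C)CO[Si](c2ccccc2)(c2ccccc2)C(C)(C)C
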